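Readings and results stem from a simulated flask from invented constants; noise was put on by code.

One equivalent of protic impurity removes one molecule of starting material for good, so we follow a single molecule and ask its chance of escaping. The impurity is the limiting reagent of this quench, being charged at less than the starting material, so in the flask that chance is 70.0%. We call this the free share: one minus c(protic impurity)/c(starting material).

| flask | starting material | protic impurity | remark | time |
|---|---|---|---|---|
| gamma | 0.090 M | 0.054 M | run made earlier |  |
| theta | 0.14 M | 0.054 M | run made earlier |  |
| alpha | 0.18 M | 0.081 M | run made earlier |  |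
| flask | 0.18 M | 0.0540 M |  | 15 min |

| run | time / min | target / % | isomer of the product A / % |
|---|---|---|---|
| gamma | 1.33 | 4.8 | 34.5 |
| gamma | 4.00 | 2.6 | 38.2 |
| gamma | 8.00 | 1.8 | 35.0 |
| gamma | 10.0 | 2.4 | 33.0 |
| gamma | 15.0 | 1.0 | 31.6 |
| theta | 1.33 | 6.2 | 38.0 |
| theta | 4.00 | 3.4 | 45.7 |
| theta | 8.00 | 3.1 | 47.8 |
| theta | 10.0 | 2.5 | 47.5 |
| theta | 15.0 | 4.4 | 46.9 |
| alpha | 3.00 | 3.8 | 40.0 |
| alpha | 6.00 | 3.1 | 42.3 |
| alpha | 10.0 | 2.6 | 42.1 |
| alpha | 12.0 | 2.4 | 41.4 |
| alpha | 15.0 | 3.0 | 41.4 |

(scatter of a reading: 0.5 percentage points)

* ratio of target to isomer of the product A at 0.15 s
* ratio of target to isomer of the product A at 12 s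
* ratio of target to isomer of the product A at 15 min
* which of target and isomer of the product A there is more of at 15 min

- what was read earlier has a scatter of 0.5 percentage points, one standard deviation
- what may be going on: starting material <-> target; starting material <-> isomer of the product A; target <-> isomer of the product A; target <-> isomer of the product B; starting material + protic impurity -> quenched substrate

The earlier runs have free shares of 40.0% in gamma, 61.4% in theta and 55.0% in alpha. At 15.0 min, isomer of the product A stands at 79.0%, 76.3% and 75.3% of those shares. On these readings an escaped molecule ends as that isomer with a chance of about 76.9%, and we reckon 53.8% of that isomer for the flask. Target over that isomer at 8.00 min reads 0.0514 in gamma and 0.0649 in theta, close given a scatter of 0.5 percentage points on small target readings, so in these two runs the late ratio barely follows the free share. But the number has no clock, and 0.15 s and 12 s lie earlier than the first reading, so we commit to the late state, with that isomer ahead.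

The forecast gives 0.4, 0.3 and 0.07 at the three times, with isomer of the product A ahead, and calls its early values “a long extrapolation”.

The flask gives 36.7, 1.36 and 0.0681, with isomer of the product A ahead at 53.1% against 3.61% of target.

    starting material ⇌ target (K = 0.402, k = 0.408 /s)
    starting material ⇌ isomer of the product A (K = 5.90, k = 0.00948 /s)
    target ⇌ isomer of the product A (k = 0.0261 /s)
    target ⇌ isomer of the product B (K = 1.20, k = 0.0609 /s)
    starting material + protic impurity → quenched substrate (k = 0.650 /M/s)

In the flask target and that isomer stand level at 0.261 min, earlier than any reading, and the free share, having no clock, does not tell this. A computed run of the flask without the turning of starting material into isomer of the product A, both ways, gives 492 instead of 36.7 at 0.15 s, so that direct step weighs heavily in the early ratio. In the neighbour charged with 0.14 M of protic impurity, the free share is 22.2%, which gives 17.1% of that isomer. The computed neighbour holds 17.6% of that isomer at 15.0 min, with target to that isomer at 0.0653.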